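## Retrosynthetic overview

1. The chroman has a hydroquinone pattern: O1 on C8a is para to the C6–OMe oxygen. The pyran ring is therefore cut at O1–C8a and C4–C4a and traced back to a para-alkylphenol whose OH becomes the C6 oxygen.
2. Forward, the phenol is dearomatised by ipso spiro-etherification (transient oxolane ring). A ring-expanding 1,2-shift of C4 from the spiro carbon to the neighbouring ring carbon then closes the pyran ring and re-aromatises the arene.
3. The quaternary C2 (R) comes from (R)-linalool. Its vinyl group becomes C3/C4 by hydroboration and B-alkyl Suzuki coupling with 4-bromo-3-methylphenol, and the C2–O bond is never broken.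
4. Side chain (C1' is the chain carbon on C2): the prenyl terminus is cleaved to the C3' aldehyde; isopropenyl addition and Johnson–Claisen rearrangement set (E)-C3'=C4'; Still–Gennari olefination sets (Z)-C7'=C8'.
5. Ring order: spiro-oxolane (transient), then the pyran ring, the only ring formed; the side chain is built afterwards, without protecting groups.

Key step: step 2

Assumption: commercial (R)-(−)-linalool of high enantiomeric purity is used; since no bond to its carbinol carbon is broken, the enantiomeric purity of the target should equal that of the linalool.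

Remark: the descriptor at the quaternary carbon reads S in 4 and in 9–12 only because CIP priorities change there; the spatial arrangement is that of (R)-linalool throughout.

## Route

Step 1
Reactants: 1 (R)-(−)-linalool; 2 9-borabicyclo[3.3.1]nonane (9-BBN); 3 4-bromo-3-methylphenol
Product: 5 4-[(3R)-3-hydroxy-3,7-dimethyloct-6-en-1-yl]-3-methylphenol, via alkylborane 4 (not isolated)
Conditions: 2 (2.2 equiv), THF, 0 °C → rt; then 3, Pd(OAc)2 (3 mol%), SPhos (6 mol%), 3 M aq K3PO4, THF, 65 °C
Reagents that add atoms: none
Why: 9-BBN should add anti-Markovnikov to the monosubstituted vinyl group only (the trisubstituted alkene reacts far more slowly, and any O–B bond at the tertiary hydroxyl is cleaved by the aqueous base), and the primary alkylborane is then joined to the aryl bromide by a B-alkyl Suzuki–Miyaura coupling with a ligand that tolerates the free phenol, the carbinol stereocentre being untouched.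

Step 2
Reactants: 5 4-[(3R)-3-hydroxy-3,7-dimethyloct-6-en-1-yl]-3-methylphenol
Product: 7 (2R)-2,8-dimethyl-2-(4-methylpent-3-en-1-yl)-3,4-dihydro-2H-chromen-6-ol, via spirodienone 6 (not isolated)
Conditions: PhI(OAc)2 (1.0 equiv), HFIP/CH2Cl2 1:3, −20 °C; evaporate; CH2Cl2, BF3·OEt2 (0.3 equiv), −78 → −20 °C
Reagents that add atoms: none
Why: Ligand exchange of the phenol on iodine(III) and loss of PhI give a phenoxenium-type species that the tethered tertiary hydroxyl traps at the para (ipso) carbon in a 5-exo closure, an oxidative dearomatising spiro-etherification with close precedent for 4-(3-hydroxyalkyl)phenols, to give spirodienone 6. BF3 then activates the dienone carbonyl, and the ring CH2 (the future C4) shifts from the spiro carbon to the neighbouring unsubstituted ring carbon, expanding the oxolane to the pyran ring, and proton loss re-aromatises the arene; the closest known reaction type is the dienone–phenol rearrangement of 1-oxaspiro[4.5]decadienones to chroman-6-ols. Carbon rather than oxygen should migrate because the cation left at the spiro carbon is an oxocarbenium ion stabilised by the ether oxygen, and the shift should go to the C–H position rather than to the methyl-bearing carbon because only that path can end by proton loss. No new stereocentre remains: C2 keeps the configuration of linalool because the oxygen attacks the arene and the C2–O bond is never broken, and the spiro centre of 6, formed as a mixture, is destroyed again. The step needs oxidation of the phenol in preference to the trisubstituted alkene, which the fast phenol–iodane exchange at low temperature and one equivalent of oxidant should secure, and the acid stage uses catalytic Lewis acid at low temperature so that neither the alkene nor the tertiary ether is ionised. In one operation O1–C8a and C4–C4a are formed, the pyran ring is closed and the phenol oxygen ends up on C6, para to O1.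

Step 3
Reactants: 7 (2R)-2,8-dimethyl-2-(4-methylpent-3-en-1-yl)-3,4-dihydro-2H-chromen-6-ol
Product: 8 (2R)-6-methoxy-2,8-dimethyl-2-(4-methylpent-3-en-1-yl)-3,4-dihydro-2H-chromene
Conditions: MeI, K2CO3, acetone, 50 °C, under argon
Reagents that add atoms: iodomethane, CI
Why: Williamson etherification of the phenolate caps the oxidation-sensitive 6-hydroxychroman as its methyl ether, while the tertiary aryl alkyl ether and the alkene are inert to base and MeI.

Step 4
Reactants: 8 (2R)-6-methoxy-2,8-dimethyl-2-(4-methylpent-3-en-1-yl)-3,4-dihydro-2H-chromene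
Product: 10 3-[(2S)-6-methoxy-2,8-dimethyl-3,4-dihydro-2H-chromen-2-yl]propanal, via diol 9 (not isolated)
Conditions: OsO4 (2 mol%), NaIO4 (4 equiv), 2,6-lutidine, dioxane/H2O 3:1, rt
Reagents that add atoms: sodium periodate (oxygen delivered through OsO4), [Na+].[O-]I(=O)(=O)=O
Why: In this Lemieux–Johnson oxidation OsO4 dihydroxylates the only alkene and periodate cleaves the diol in situ to the C3' aldehyde and acetone, the arene not being attacked by either oxidant and 2,6-lutidine suppressing over-oxidation.

Step 5
Reactants: 10 3-[(2S)-6-methoxy-2,8-dimethyl-3,4-dihydro-2H-chromen-2-yl]propanal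
Product: 11 (3RS)-5-[(2S)-6-methoxy-2,8-dimethyl-3,4-dihydro-2H-chromen-2-yl]-2-methylpent-1-en-3-ol
Conditions: isopropenylmagnesium bromide (1.3 equiv), THF, −78 → 0 °C; aq NH4Cl
Reagents that add atoms: isopropenylmagnesium bromide, CC(=C)[Mg]Br
Why: Grignard 1,2-addition to the aldehyde gives the secondary allylic alcohol, whose new carbinol centre is formed without control, which does not matter because it becomes sp2 in step 6.

Step 6
Reactants: 11 (3RS)-5-[(2S)-6-methoxy-2,8-dimethyl-3,4-dihydro-2H-chromen-2-yl]-2-methylpent-1-en-3-ol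
Product: 13 ethyl (4E)-7-[(2R)-6-methoxy-2,8-dimethyl-3,4-dihydro-2H-chromen-2-yl]-4-methylhept-4-enoate, via ketene acetal 12 (not isolated)
Conditions: MeC(OEt)3 (8 equiv), EtCO2H (10 mol%), 140 °C, EtOH distilled off
Reagents that add atoms: triethyl orthoacetate, CCOC(C)(OCC)OCC
Why: In this Johnson–Claisen rearrangement acid-catalysed exchange gives the allyl ketene acetal, whose chair transition state with the chromanyl-ethyl residue equatorial (axial placement clashes with the ethoxy group) should give the (E)-trisubstituted C3'=C4' alkene from either carbinol epimer.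

Step 7
Reactants: 13 ethyl (4E)-7-[(2R)-6-methoxy-2,8-dimethyl-3,4-dihydro-2H-chromen-2-yl]-4-methylhept-4-enoate
Product: 14 (4E)-7-[(2R)-6-methoxy-2,8-dimethyl-3,4-dihydro-2H-chromen-2-yl]-4-methylhept-4-enal
Conditions: DIBAL-H (1.05 equiv), CH2Cl2, −78 °C; aq Rochelle salt
Reagents that add atoms: none
Why: Partial reduction of the ester with DIBAL-H at −78 °C stops at the aluminium hemiacetal, which releases the aldehyde only on work-up, and the ethers and the alkene are inert.

Step 8
Reactants: 14 (4E)-7-[(2R)-6-methoxy-2,8-dimethyl-3,4-dihydro-2H-chromen-2-yl]-4-methylhept-4-enal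
Product: 15 ethyl (2Z,6E)-9-[(2R)-6-methoxy-2,8-dimethyl-3,4-dihydro-2H-chromen-2-yl]-2,6-dimethylnona-2,6-dienoate
Conditions: (CF3CH2O)2P(O)CH(CH3)CO2Et, KHMDS, 18-crown-6, THF, −78 °C
Reagents that add atoms: ethyl 2-[bis(2,2,2-trifluoroethoxy)phosphoryl]propanoate, CCOC(=O)C(C)P(=O)(OCC(F)(F)F)OCC(F)(F)F
Why: In this Still–Gennari variant of the Horner–Wadsworth–Emmons reaction the electron-poor phosphonate with a dissociated potassium counter-ion eliminates from the kinetic syn adduct faster than it equilibrates, which should give the (Z)-2-methylenoate with the chain cis to the ester.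

Step 9
Reactants: 15 ethyl (2Z,6E)-9-[(2R)-6-methoxy-2,8-dimethyl-3,4-dihydro-2H-chromen-2-yl]-2,6-dimethylnona-2,6-dienoate
Product: 16 (2Z,6E)-9-[(2R)-6-methoxy-2,8-dimethyl-3,4-dihydro-2H-chromen-2-yl]-2,6-dimethylnona-2,6-dienoic acid (target)
Conditions: LiOH·H2O, THF/MeOH/H2O, 40 °C; then 1 M HCl to pH 3
Reagents that add atoms: lithium hydroxide, [Li+].[OH-]
Why: Saponification with LiOH cleaves the hindered ester under conditions mild enough that the (Z)-enoate should not isomerise, and both ethers and the C2 stereocentre are inert to base and to the brief acidification.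

## Compound list

1 | (R)-(−)-linalool, (3R)-3,7-dimethylocta-1,6-dien-3-ol | C=C[C@](C)(O)CCC=C(C)C | starting material
2 | 9-borabicyclo[3.3.1]nonane (9-BBN, drawn as the monomer) | B1C2CCCC1CCC2 | starting material
3 | 4-bromo-3-methylphenol | Cc1cc(O)ccc1Br | starting material
4 | 9-[(3S)-3-hydroxy-3,7-dimethyloct-6-en-1-yl]-9-borabicyclo[3.3.1]nonane | C1CC2CCCC(C1)B2CC[C@](C)(O)CCC=C(C)C | intermediate (not isolated)
5 | 4-[(3R)-3-hydroxy-3,7-dimethyloct-6-en-1-yl]-3-methylphenol | Cc1cc(O)ccc1CC[C@](C)(O)CCC=C(C)C | intermediate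
6 | (2R)-2,6-dimethyl-2-(4-methylpent-3-en-1-yl)-1-oxaspiro[4.5]deca-6,9-dien-8-one (both epimers at the spiro carbon) | CC1=CC(=O)C=CC12CC[C@](C)(O2)CCC=C(C)C | intermediate (not isolated)
7 | (2R)-2,8-dimethyl-2-(4-methylpent-3-en-1-yl)-3,4-dihydro-2H-chromen-6-ol | Oc1cc(C)c2c(c1)CC[C@@](C)(CCC=C(C)C)O2 | intermediate
8 | (2R)-6-methoxy-2,8-dimethyl-2-(4-methylpent-3-en-1-yl)-3,4-dihydro-2H-chromene | COc1cc(C)c2c(c1)CC[C@@](C)(CCC=C(C)C)O2 | intermediate
9 | (3RS)-5-[(2S)-6-methoxy-2,8-dimethyl-3,4-dihydro-2H-chromen-2-yl]-2-methylpentane-2,3-diol | COc1cc(C)c2c(c1)CC[C@@](C)(CCC(O)C(C)(C)O)O2 | intermediate (not isolated)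
10 | 3-[(2S)-6-methoxy-2,8-dimethyl-3,4-dihydro-2H-chromen-2-yl]propanal | COc1cc(C)c2c(c1)CC[C@@](C)(CCC=O)O2 | intermediate
11 | (3RS)-5-[(2S)-6-methoxy-2,8-dimethyl-3,4-dihydro-2H-chromen-2-yl]-2-methylpent-1-en-3-ol | COc1cc(C)c2c(c1)CC[C@@](C)(CCC(O)C(C)=C)O2 | intermediate
12 | (2S)-2-{3-[(1-ethoxyethenyl)oxy]-4-methylpent-4-en-1-yl}-6-methoxy-2,8-dimethyl-3,4-dihydro-2H-chromene | COc1cc(C)c2c(c1)CC[C@@](C)(CCC(OC(=C)OCC)C(C)=C)O2 | intermediate (not isolated)
13 | ethyl (4E)-7-[(2R)-6-methoxy-2,8-dimethyl-3,4-dihydro-2H-chromen-2-yl]-4-methylhept-4-enoate | COc1cc(C)c2c(c1)CC[C@@](C)(CC/C=C(\C)CCC(=O)OCC)O2 | intermediate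
14 | (4E)-7-[(2R)-6-methoxy-2,8-dimethyl-3,4-dihydro-2H-chromen-2-yl]-4-methylhept-4-enal | COc1cc(C)c2c(c1)CC[C@@](C)(CC/C=C(\C)CCC=O)O2 | intermediate
15 | ethyl (2Z,6E)-9-[(2R)-6-methoxy-2,8-dimethyl-3,4-dihydro-2H-chromen-2-yl]-2,6-dimethylnona-2,6-dienoate | COc1cc(C)c2c(c1)CC[C@@](C)(CC/C=C(\C)CC/C=C(/C)C(=O)OCC)O2 | intermediate
16 | (2Z,6E)-9-[(2R)-6-methoxy-2,8-dimethyl-3,4-dihydro-2H-chromen-2-yl]-2,6-dimethylnona-2,6-dienoic acid | COc1cc(C)c2c(c1)CC[C@@](C)(CC/C=C(\C)CC/C=C(/C)C(=O)O)O2 | target

## Step count and risks

Total step count: 9. Longest linear sequence: 9 steps (from 1).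

Steps most likely to fail:

**Step 2 (key step).** The 1,2-shift may take the other course (migration towards the methyl-bearing carbon followed by a methyl shift). The Lewis acid may also ionise the trisubstituted alkene, or the electron-rich product may be over-oxidised. The fallback sets out from alkylborane 4 (made from 1 and 2 as in step 1) and comes back at 7, using quinone chemistry in place of the rearrangement. Commercial 4-methoxy-2-methylphenol is brominated at its only free ortho position (NBS, MeCN, 0 °C) to give 2-bromo-4-methoxy-6-methylphenol F1. F1 is coupled with 4 under the conditions of step 1 to give 2-[(3R)-3-hydroxy-3,7-dimethyloct-6-en-1-yl]-4-methoxy-6-methylphenol F2. Oxidative demethylation (CAN, MeCN/H2O, 0 °C) should give the quinone 2-[(3R)-3-hydroxy-3,7-dimethyloct-6-en-1-yl]-6-methylcyclohexa-2,5-diene-1,4-dione F3. Reductive cyclisation of F3 (ascorbic acid, cat. HCl, MeOH, rt) is the ring closure known from tocopherylquinones: the tertiary hydroxyl adds to the flanked ring carbonyl and the hemiketal is reduced. It should give 7 with the C2–O bond intact.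

**Step 1.** Oxidative addition into the electron-rich bromophenoxide may be slow, so that protodeboronation and β-hydride elimination of the alkylborane compete. The fallback sets out from 1 and comes back at 5. A Heck reaction of 1 with commercial 4-iodo-3-methylphenol (Pd(OAc)2, Bu4NCl, NaHCO3, DMF, 60 °C) should give 4-[(1E,3R)-3-hydroxy-3,7-dimethylocta-1,6-dien-1-yl]-3-methylphenol F4; the tertiary carbinol offers no β-hydrogen on that side. Diimide reduction (TsNHNH2, NaOAc, THF/H2O, reflux) should then saturate the disubstituted styrene double bond in preference to the trisubstituted one and give 5.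

**Step 8.** Equilibration of the olefination adducts may erode the Z-selectivity and give a geometric mixture that is hard to separate. The fallback sets out from 14 and comes back at 15. Olefination with the ylide from (1-iodoethyl)triphenylphosphonium iodide (NaHMDS, THF, −78 °C) should give the (Z)-iodoalkene (2R)-2-[(3E,7Z)-8-iodo-4-methylnona-3,7-dien-1-yl]-6-methoxy-2,8-dimethyl-3,4-dihydro-2H-chromene F5. Palladium-catalysed ethoxycarbonylation (Pd(PPh3)4, CO 1 atm, EtOH, Et3N, DMF, 60 °C) replaces iodine with retention of alkene geometry and gives 15.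

## Further compounds

F1 | step 2 | 2-bromo-4-methoxy-6-methylphenol | COc1cc(C)c(O)c(Br)c1
F2 | step 2 | 2-[(3R)-3-hydroxy-3,7-dimethyloct-6-en-1-yl]-4-methoxy-6-methylphenol | COc1cc(C)c(O)c(CC[C@](C)(O)CCC=C(C)C)c1
F3 | step 2 | 2-[(3R)-3-hydroxy-3,7-dimethyloct-6-en-1-yl]-6-methylcyclohexa-2,5-diene-1,4-dione | CC1=CC(=O)C=C(CC[C@](C)(O)CCC=C(C)C)C1=O
F4 | step 1 | 4-[(1E,3R)-3-hydroxy-3,7-dimethylocta-1,6-dien-1-yl]-3-methylphenol | Cc1cc(O)ccc1/C=C/[C@](C)(O)CCC=C(C)C
F5 | step 8 | (2R)-2-[(3E,7Z)-8-iodo-4-methylnona-3,7-dien-1-yl]-6-methoxy-2,8-dimethyl-3,4-dihydro-2H-chromene | COc1cc(C)c2c(c1)CC[C@@](C)(CC/C=C(\C)CC/C=C(/C)I)O2
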